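**Strategy.** Ring C (the pyran of the flavan) is opened at C4–C4a. Its precursor is an open (S)-aryl 1-arylallyl ether. Ring A carries Br on C4a, ortho to O1, and a prenyl ether on O7. Ring B is complete. In one pot 9-BBN selects the C3=C4 vinyl group, the only monosubstituted alkene present, and Pd joins C4 to C4a (intramolecular B-alkyl Suzuki–Miyaura coupling). This closes ring C regiospecifically under basic conditions that cannot ionise the benzylic C2–O1 bond. C2 is set earlier by Cu/pybox propargylic etherification. A final aromatic Claisen shift turns the O7-prenyl ether into the C6 1,1-dimethylallyl group and the free 7-OH.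

Key step: step 8

Remark: flavan numbering (O1, C2, C3, C4, C4a, C5–C8, C8a; ring B primed) is also used for the open precursors.
Assumption: 2-bromo-4,5-dihydroxybenzaldehyde is taken as a catalogue compound.
Assumption: the antipode of Ph-pybox that leads to (S)-11 is used. Both antipodes are commercial, and the sense of induction is to be confirmed on the first run.

Step 1
Reactants: 1 4-bromoresorcinol (4-bromobenzene-1,3-diol)
Product: 2 2-bromo-5-(3-methylbut-2-enyloxy)phenol
Conditions: prenyl bromide (1.0 equiv), K2CO3 (1.0 equiv), acetone, 0 °C to rt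
Reagents that add atoms: prenyl bromide (1-bromo-3-methylbut-2-ene), CC(C)=CCBr
Why: Williamson ether synthesis in which one equivalent of the allylic bromide should alkylate mainly the unhindered OH para to bromine rather than the OH flanked by bromine, the isomeric and double ethers being removed by chromatography.

Step 2
Reactants: 3 2-bromo-4,5-dihydroxybenzaldehyde
Product: 4 2-bromo-5-hydroxy-4-(2-methylbut-3-yn-2-yloxy)benzaldehyde
Conditions: 3-chloro-3-methylbut-1-yne (1.2 equiv), K2CO3 (1.0 equiv), KI (cat.), acetone, reflux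
Reagents that add atoms: 3-chloro-3-methylbut-1-yne, C#CC(C)(C)Cl
Why: Base-mediated O-propargylation of a phenol with a tertiary propargylic chloride, in which one equivalent of weak base ionises only the more acidic 4-OH (para to the formyl group), as in the selective 4-O-alkylation of protocatechualdehyde.

Step 3
Reactants: 4 2-bromo-5-hydroxy-4-(2-methylbut-3-yn-2-yloxy)benzaldehyde
Product: 7 5-bromo-8-hydroxy-2,2-dimethyl-2H-chromene-6-carbaldehyde, via allenyl dienone 5 (not isolated), via o-quinone methide 6 (not isolated)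
Conditions: PhNEt2, 190 °C, Ar
Reagents that add atoms: none
Why: Thermal aryl propargyl ether cascade (propargyl Claisen rearrangement to the only free ortho carbon, enolisation, 1,5-H shift and oxa-6π electrocyclisation), the standard entry to 2,2-dimethyl-2H-chromenes.

Step 4
Reactants: 7 5-bromo-8-hydroxy-2,2-dimethyl-2H-chromene-6-carbaldehyde
Product: 8 8-hydroxy-2,2-dimethyl-5-(3-methylbut-2-enyl)-2H-chromene-6-carbaldehyde
Conditions: prenylSnBu3 (1.3 equiv), Pd(PPh3)4 (5 mol %), DMF, 100 °C
Reagents that add atoms: tributyl(3-methylbut-2-enyl)stannane, CCCC[Sn](CCCC)(CCCC)CC=C(C)C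
Why: Migita–Kosugi–Stille allylation, in which oxidative addition is helped by the ortho formyl group and reductive elimination at the unsubstituted terminus of the prenyl–palladium unit should give the linear prenyl arene under neutral conditions that tolerate the free phenol and the aldehyde.

Step 5
Reactants: 8 8-hydroxy-2,2-dimethyl-5-(3-methylbut-2-enyl)-2H-chromene-6-carbaldehyde
Product: 10 rac-1-[8-acetoxy-2,2-dimethyl-5-(3-methylbut-2-enyl)-2H-chromen-6-yl]prop-2-ynyl acetate, via bis(bromomagnesium) alkoxide 9 (not isolated)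
Conditions: HC≡CMgBr (3 equiv), THF, 0 °C to rt; then Ac2O (4 equiv), DMAP (cat.), 0 °C to rt
Reagents that add atoms: ethynylmagnesium bromide, C#C[Mg]Br; acetic anhydride, CC(=O)OC(C)=O
Why: 1,2-Addition of an alkynyl Grignard reagent to the aldehyde (the first equivalent is spent on the phenol) and in situ O-acylation of both magnesium oxides, which creates C2 as a racemate, installs the leaving group and masks the chromene 8-OH in one flask.

Step 6
Reactants: 10 rac-1-[8-acetoxy-2,2-dimethyl-5-(3-methylbut-2-enyl)-2H-chromen-6-yl]prop-2-ynyl acetate; 2 2-bromo-5-(3-methylbut-2-enyloxy)phenol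
Product: 11 (S)-6-{1-[2-bromo-5-(3-methylbut-2-enyloxy)phenoxy]prop-2-ynyl}-2,2-dimethyl-5-(3-methylbut-2-enyl)-2H-chromen-8-yl acetate
Conditions: 2 (1.3 equiv), CuOTf·½C6H6 (5 mol %), Ph-pybox (10 mol %), i-Pr2NEt (1.2 equiv), ClCH2CH2Cl, −10 °C
Reagents that add atoms: none
Why: Copper-catalysed enantioselective propargylic etherification of a propargylic ester with a phenol, in which both enantiomers of 10 ionise to the same planar copper–allenylidene and the pybox ligand shields one face of its γ-carbon, so that the phenoxide of 2 should form the C2–O1 bond with (S) configuration.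

Step 7
Reactants: 11 (S)-propargylic aryl ether
Product: 12 (S)-6-{1-[2-bromo-5-(3-methylbut-2-enyloxy)phenoxy]prop-2-enyl}-2,2-dimethyl-5-(3-methylbut-2-enyl)-2H-chromen-8-yl acetate
Conditions: H2 (1 atm), Lindlar catalyst, quinoline, EtOAc, rt, stopped after one equivalent of H2
Reagents that add atoms: none
Why: Lindlar semihydrogenation, which stops at the alkene for a terminal alkyne and leaves the aryl bromide, both prenyl groups, the chromene alkene and the C2–O1 bond untouched, so that C2 keeps its configuration.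

Step 8
Reactants: 12 (S)-allylic aryl ether
Product: 14 6-[(2S)-7-(3-methylbut-2-enyloxy)chroman-2-yl]-2,2-dimethyl-5-(3-methylbut-2-enyl)-2H-chromen-8-ol, via B-alkyl-9-BBN adduct 13 (not isolated)
Conditions: 9-BBN (1.2 equiv), THF, 0 °C to rt; then PdCl2(dppf)·CH2Cl2 (5 mol %), 3 M aq NaOH, THF (0.01 M), 65 °C
Reagents that add atoms: none
Why: 9-BBN adds anti-Markovnikov to the C3=C4 vinyl group and puts boron on C4 (13); hydroxide turns the borane into its borate, Pd(0) inserts into the C4a–Br bond, intramolecular transmetalation gives a seven-membered palladacycle and reductive elimination forms C4–C4a. The closest known reaction type is the hydroboration/intramolecular B-alkyl Suzuki–Miyaura sequence that converts ω-alkenyl haloarenes into benzo-fused five- and six-membered rings. Ring C is thus closed as a six-membered ring by sp3–sp2 reductive elimination, a closure free of the 5-exo/6-endo ambiguity of Heck or radical cyclisations of the same allyl ether. No stereocentre is created, and C2 keeps its (S) configuration because none of its bonds is touched and the medium is basic, so that the p-alkoxybenzylic C2–O1 bond cannot ionise. The step needs chemoselective hydroboration, secured by the steric demand of 9-BBN (one monosubstituted vinyl group against two trisubstituted prenyl alkenes and the hindered cis-disubstituted chromene alkene), and site selectivity on ring A, secured by the bromine on C4a, which excludes C8, while high dilution disfavours intermolecular coupling. The aqueous NaOH that activates boron also saponifies the aryl acetate, so that the 5'-OH is released in the same flask.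

Step 9
Reactants: 14 (2S)-7-prenyloxyflavan
Product: 16 kazinol H, via ortho-dienone 15 (not isolated)
Conditions: PhNEt2, 200 °C, sealed tube, Ar
Reagents that add atoms: none
Why: Aromatic Claisen rearrangement ([3,3] shift, then tautomerisation of the dienone), which transfers the prenyl group with allylic inversion to C6, the ortho carbon that is para to O1 and not flanked by two oxygens, as with related 2,4-dioxygenated aryl prenyl ethers, frees the 7-OH and does not involve C2.

**Compound list**

1 | 4-bromoresorcinol (4-bromobenzene-1,3-diol) | Oc1ccc(Br)c(O)c1 | starting material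
2 | 2-bromo-5-(3-methylbut-2-enyloxy)phenol | Oc1cc(OCC=C(C)C)ccc1Br | intermediate
3 | 2-bromo-4,5-dihydroxybenzaldehyde | O=Cc1cc(O)c(O)cc1Br | starting material
4 | 2-bromo-5-hydroxy-4-(2-methylbut-3-yn-2-yloxy)benzaldehyde | O=Cc1cc(O)c(OC(C)(C)C#C)cc1Br | intermediate
5 | allenyl dienone: 2-bromo-5-hydroxy-3-(3-methylbuta-1,2-dienyl)-4-oxocyclohexa-1,5-diene-1-carbaldehyde (racemic) | O=CC1=C(Br)C(C=C=C(C)C)C(=O)C(O)=C1 | intermediate
6 | o-quinone methide: 2-bromo-5-hydroxy-3-(3-methylbut-2-enylidene)-4-oxocyclohexa-1,5-diene-1-carbaldehyde | O=CC1=C(Br)C(=CC=C(C)C)C(=O)C(O)=C1 | intermediate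
7 | 5-bromo-8-hydroxy-2,2-dimethyl-2H-chromene-6-carbaldehyde | O=Cc1cc(O)c2OC(C)(C)C=Cc2c1Br | intermediate
8 | 8-hydroxy-2,2-dimethyl-5-(3-methylbut-2-enyl)-2H-chromene-6-carbaldehyde | O=Cc1cc(O)c2OC(C)(C)C=Cc2c1CC=C(C)C | intermediate
9 | bis(bromomagnesium) salt of rac-6-(1-hydroxyprop-2-ynyl)-2,2-dimethyl-5-(3-methylbut-2-enyl)-2H-chromen-8-ol | C#CC(O[Mg]Br)c1cc(O[Mg]Br)c2OC(C)(C)C=Cc2c1CC=C(C)C | intermediate
10 | rac-1-[8-acetoxy-2,2-dimethyl-5-(3-methylbut-2-enyl)-2H-chromen-6-yl]prop-2-ynyl acetate | C#CC(OC(C)=O)c1cc(OC(C)=O)c2OC(C)(C)C=Cc2c1CC=C(C)C | intermediate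
11 | (S)-6-{1-[2-bromo-5-(3-methylbut-2-enyloxy)phenoxy]prop-2-ynyl}-2,2-dimethyl-5-(3-methylbut-2-enyl)-2H-chromen-8-yl acetate | Brc1ccc(OCC=C(C)C)cc1O[C@H](c1cc(OC(C)=O)c2c(c1CC=C(C)C)C=CC(C)(C)O2)C#C | intermediate
12 | (S)-6-{1-[2-bromo-5-(3-methylbut-2-enyloxy)phenoxy]prop-2-enyl}-2,2-dimethyl-5-(3-methylbut-2-enyl)-2H-chromen-8-yl acetate | Brc1ccc(OCC=C(C)C)cc1O[C@H](c1cc(OC(C)=O)c2c(c1CC=C(C)C)C=CC(C)(C)O2)C=C | intermediate
13 | (S)-6-{3-(9-borabicyclo[3.3.1]nonan-9-yl)-1-[2-bromo-5-(3-methylbut-2-enyloxy)phenoxy]propyl}-2,2-dimethyl-5-(3-methylbut-2-enyl)-2H-chromen-8-yl acetate | Brc1ccc(OCC=C(C)C)cc1O[C@H](c1cc(OC(C)=O)c2c(c1CC=C(C)C)C=CC(C)(C)O2)CCB1C2CCCC1CCC2 | intermediate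
14 | 6-[(2S)-7-(3-methylbut-2-enyloxy)chroman-2-yl]-2,2-dimethyl-5-(3-methylbut-2-enyl)-2H-chromen-8-ol | CC(C)=CCOc1ccc2c(c1)O[C@H](c1cc(O)c3c(c1CC=C(C)C)C=CC(C)(C)O3)CC2 | intermediate
15 | ortho-dienone: (2S)-2-[8-hydroxy-2,2-dimethyl-5-(3-methylbut-2-enyl)-2H-chromen-6-yl]-6-(2-methylbut-3-en-2-yl)-3,4-dihydro-2H-chromen-7(6H)-one, both C6 epimers | C=CC(C)(C)C1C=C2CC[C@@H](c3cc(O)c4c(c3CC=C(C)C)C=CC(C)(C)O4)OC2=CC1=O | intermediate
16 | kazinol H: (2S)-2-[8-hydroxy-2,2-dimethyl-5-(3-methylbut-2-enyl)-2H-chromen-6-yl]-6-(2-methylbut-3-en-2-yl)chroman-7-ol | C=CC(C)(C)c1cc2c(cc1O)O[C@H](c1cc(O)c3c(c1CC=C(C)C)C=CC(C)(C)O3)CC2 | target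

**Total step count:** 9. **Longest linear sequence:** 8 (steps 2–9, from 3).

**Steps most likely to fail**

Step 8 (key step). Ring closure may lose out to protodeboronation or to β-hydride elimination from the alkylpalladium species. Pd(0)-induced cleavage of the O7-prenyl ether in the hot basic medium is a further risk. The fallback keeps the bond but replaces transmetalation with cross-electrophile coupling, and it sets out from 12. Hydroboration with 9-BBN and oxidative work-up (H2O2, NaOH, which also removes the acetate) gives the primary alcohol F1. Appel iodination (I2, PPh3, imidazole) gives the primary iodide F2. Nickel-catalysed intramolecular reductive coupling of the aryl bromide with the alkyl iodide (NiBr2·glyme, 4,4'-di-tert-butyl-2,2'-bipyridine, Zn, DMA) then closes ring C and comes back to the route at 14.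

Step 6. The hindered ortho-bromophenol may add slowly, and the ortho-prenyl group may erode facial selectivity. C-propargylation of ring A, or capture of the cationic γ-carbon by the neighbouring prenyl alkene, may also compete. The fallback replaces the copper–allenylidene chemistry and step 7 by iridium-catalysed asymmetric allylic etherification, and it sets out from 8. Wittig olefination with Ph3P=CHCO2Et gives the (E)-enoate F3, and DIBAL-H reduction gives the (E)-allylic alcohol F4. ClCO2Me/pyridine gives the bis(methyl carbonate) F5. [Ir(cod)Cl]2/chiral phosphoramidite with the lithium phenoxide of 2 gives the branched (S)-allyl aryl ether F6, the carbonate analogue of 12. F6 is taken through the conditions of step 8, in which NaOH removes the aryl carbonate, and the route is rejoined at 14.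

Step 9. The [3,3] shift may go in part to C8. The product may isomerise further (abnormal Claisen rearrangement), or the 7-OH may add to the new vinyl group at the temperature needed. The fallback forms the C6–C bond by cross-coupling instead of by sigmatropy, and it sets out from 10. Compound 10 is etherified under the conditions of step 6 with an excess of commercial, symmetric 4,6-dibromobenzene-1,3-diol to give the (S)-propargylic dibromoaryl ether F7. Lindlar semihydrogenation gives the (S)-allylic dibromoaryl ether F8. The conditions of step 8 (one more equivalent of 9-BBN for the free phenol) close ring C at the bromine ortho to O1, the only one within reach, and give the (2S)-6-bromoflavan-7-ol F9. γ-Selective Suzuki–Miyaura coupling with 3-methylbut-2-enylboronic acid pinacol ester (Pd/bulky biarylphosphine, aq K3PO4, THF) installs the 1,1-dimethylallyl group and comes back to the route at 16.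

**Further compounds**

F1 | step 8 | primary alcohol, (S)-3-[2-bromo-5-(3-methylbut-2-enyloxy)phenoxy]-3-[8-hydroxy-2,2-dimethyl-5-(3-methylbut-2-enyl)-2H-chromen-6-yl]propan-1-ol | Brc1ccc(OCC=C(C)C)cc1O[C@H](c1cc(O)c2c(c1CC=C(C)C)C=CC(C)(C)O2)CCO
F2 | step 8 | primary iodide, (S)-6-{1-[2-bromo-5-(3-methylbut-2-enyloxy)phenoxy]-3-iodopropyl}-2,2-dimethyl-5-(3-methylbut-2-enyl)-2H-chromen-8-ol | Brc1ccc(OCC=C(C)C)cc1O[C@H](c1cc(O)c2c(c1CC=C(C)C)C=CC(C)(C)O2)CCI
F3 | step 6 | (E)-enoate, ethyl (E)-3-[8-hydroxy-2,2-dimethyl-5-(3-methylbut-2-enyl)-2H-chromen-6-yl]acrylate | CCOC(=O)/C=C/c1cc(O)c2OC(C)(C)C=Cc2c1CC=C(C)C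
F4 | step 6 | (E)-allylic alcohol, 6-[(E)-3-hydroxyprop-1-enyl]-2,2-dimethyl-5-(3-methylbut-2-enyl)-2H-chromen-8-ol | OC/C=C/c1cc(O)c2OC(C)(C)C=Cc2c1CC=C(C)C
F5 | step 6 | bis(methyl carbonate) of F4 | COC(=O)OC/C=C/c1cc(OC(=O)OC)c2OC(C)(C)C=Cc2c1CC=C(C)C
F6 | step 6 | branched (S)-allyl aryl ether, (S)-6-{1-[2-bromo-5-(3-methylbut-2-enyloxy)phenoxy]prop-2-enyl}-2,2-dimethyl-5-(3-methylbut-2-enyl)-2H-chromen-8-yl methyl carbonate | Brc1ccc(OCC=C(C)C)cc1O[C@H](c1cc(OC(=O)OC)c2c(c1CC=C(C)C)C=CC(C)(C)O2)C=C
F7 | step 9 | (S)-propargylic dibromoaryl ether, (S)-6-[1-(2,4-dibromo-5-hydroxyphenoxy)prop-2-ynyl]-2,2-dimethyl-5-(3-methylbut-2-enyl)-2H-chromen-8-yl acetate | Oc1cc(O[C@H](c2cc(OC(C)=O)c3c(c2CC=C(C)C)C=CC(C)(C)O3)C#C)c(Br)cc1Br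
F8 | step 9 | (S)-allylic dibromoaryl ether, (S)-6-[1-(2,4-dibromo-5-hydroxyphenoxy)prop-2-enyl]-2,2-dimethyl-5-(3-methylbut-2-enyl)-2H-chromen-8-yl acetate | Oc1cc(O[C@H](c2cc(OC(C)=O)c3c(c2CC=C(C)C)C=CC(C)(C)O3)C=C)c(Br)cc1Br
F9 | step 9 | (2S)-6-bromoflavan-7-ol, (2S)-6-bromo-2-[8-hydroxy-2,2-dimethyl-5-(3-methylbut-2-enyl)-2H-chromen-6-yl]chroman-7-ol | Brc1cc2c(cc1O)O[C@H](c1cc(O)c3c(c1CC=C(C)C)C=CC(C)(C)O3)CC2
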